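**Assumption:** benzodioxane locants are O1–C2(aryl)–C3(CH2X)–O4, with the aryloxy group at C5 and iodine/allyl at C7; the target SMILES is then the trans-(2S,3S) isomer. The route is a paper design and has not been run.

## Retrosynthetic overview

1. Magnolianin ⇐ MOM removal ⇐ Williamson ether of magnolol 28 with chloromethyl-benzodioxane 23. Each allyl group enters by Suzuki allylation of one C–X bond (steps 2, 11, 13).
2. The dioxane ring (formed last) ⇐ acid-mediated benzylic C2–O1 closure of diol 21, trans relayed from C3.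
3. 21 ⇐ ring-B aryl Grignard + lactol of benzodioxanone 18. 18 ⇐ Baeyer–Villiger/Dakin 1,2-aryl shift (C→O) of o-alkoxybenzaldehyde 15; the formyl group is the placeholder for O1. The lactone ring forms first and is then traded for the dioxane ring.
4. 15 ⇐ salicylaldehyde 7 + methyl (R)-glycidate by a new phosphonium-mediated chloro-aryloxylation (C3–O4 bond, inversion). The same 7 ⇒ Dakin ⇒ ring-B catechol.
5. 7 ⇐ catechol + 1-bromo-4-iodobenzene (Ullmann, allylation, para-iodination, ortho-formylation). Magnolol ⇐ 2-bromophenol (iodination, allylation, borylation, Suzuki cross-coupling of the two halves).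

## Route

Step 1
Reactants: 1 catechol; 2 1-bromo-4-iodobenzene
Product: 3 2-(4-bromophenoxy)phenol
Conditions: CuI (10 mol %), picolinic acid (20 mol %), K3PO4, DMSO, 80 °C; 1 in 3-fold excess
Reagents that add atoms: none
Why: Ullmann-type Cu-catalysed O-arylation reacts at C–I well before C–Br, and excess catechol holds it at mono-arylation.

Step 2
Reactants: 3 2-(4-bromophenoxy)phenol; 4 potassium allyltrifluoroborate
Product: 5 2-(4-allylphenoxy)phenol
Conditions: 4 (1.3 equiv), PdCl2(dtbpf) (2 mol %), K2CO3, THF/H2O, 65 °C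
Reagents that add atoms: none
Why: Suzuki–Miyaura sp2–sp3 coupling of the single aryl bromide tolerates the free phenol, and this one allyl group is later carried into both diaryl ether units.

Step 3
Reactants: 5 2-(4-allylphenoxy)phenol
Product: 6 2-(4-allylphenoxy)-4-iodophenol
Conditions: NIS (1.0 equiv), TFA (cat.), MeCN, −10 → 0 °C
Reagents that add atoms: N-iodosuccinimide, O=C1CCC(=O)N1I
Why: Electrophilic aromatic iodination goes para to the free OH on the more electron-rich ring far faster than NIS attacks the isolated terminal alkene.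

Step 4
Reactants: 6 2-(4-allylphenoxy)-4-iodophenol
Product: 7 3-(4-allylphenoxy)-2-hydroxy-5-iodobenzaldehyde
Conditions: MgCl2, Et3N, (CH2O)n, MeCN, 80 °C
Reagents that add atoms: paraformaldehyde (formaldehyde), C=O
Why: Magnesium-phenoxide-directed ortho-formylation (Casnati–Skattebøl) puts CHO on the only free position ortho to OH, where it marks the site of the third oxygen.

Step 5
Reactants: 7 3-(4-allylphenoxy)-2-hydroxy-5-iodobenzaldehyde
Product: 9 3-(4-allylphenoxy)-5-iodobenzene-1,2-diol, via aryl formate 8 (not isolated)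
Conditions: 30% H2O2, NaOH, THF/H2O, 0 °C, N2; then HCl
Reagents that add atoms: hydrogen peroxide, OO
Why: Dakin oxidation; the hydroperoxide adduct of the o-hydroxybenzaldehyde undergoes a 1,2-aryl shift from carbon to oxygen, the formate is hydrolysed in the flask, and alkaline H2O2 leaves the allyl group alone.

Step 6
Reactants: 9 3-(4-allylphenoxy)-5-iodobenzene-1,2-diol
Product: 10 1-(4-allylphenoxy)-5-iodo-2,3-bis(methoxymethoxy)benzene
Conditions: NaH, MOMCl, DMF, 0 °C
Reagents that add atoms: chloromethyl methyl ether, COCCl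
Why: O-alkylation of the catecholate (MOM protection) masks both phenols for the organometallic and basic steps and comes off under mild acid.

Step 7
Reactants: 7 3-(4-allylphenoxy)-2-hydroxy-5-iodobenzaldehyde; 11 methyl (2R)-oxirane-2-carboxylate (methyl (R)-glycidate)
Product: 15 methyl (2R)-2-[2-(4-allylphenoxy)-6-formyl-4-iodophenoxy]-3-chloropropanoate, via sodium aryloxide 12 (not isolated), via aryloxyphosphonium chloride 13 (not isolated), via alkoxyphosphonium aryloxide 14 (not isolated)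
Conditions: NaH, THF, 0 °C; Ph3PCl2, CH2Cl2, −20 °C; then 11, 23 → 40 °C
Reagents that add atoms: dichlorotriphenylphosphorane, ClP(Cl)(c1ccccc1)(c1ccccc1)c1ccccc1
Why: Proposed new method: deoxygenative anti-chloro-aryloxylation of an epoxide, in which the epoxide oxygen binds the oxophilic aryloxyphosphonium 13 while its only chloride opens the unhindered C3 (the regiochemistry HCl shows with glycidates), giving the Mitsunobu-type ion pair 14 whose aryloxide displaces Ph3P=O at the α-ester carbon by SN2 with inversion, so C2 of 15 is R (the letter is kept only because CH2Cl now outranks CO2Me); the closest known reactions are the Ph3PCl2 deoxydichlorination of epoxides and the Mitsunobu etherification of α-hydroxy esters.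

Step 8
Reactants: 15 methyl (2R)-2-[2-(4-allylphenoxy)-6-formyl-4-iodophenoxy]-3-chloropropanoate
Product: 18 (3R)-5-(4-allylphenoxy)-3-(chloromethyl)-7-iodo-1,4-benzodioxin-2(3H)-one, via aryl formate 16 (not isolated), via phenol ester 17 (not isolated)
Conditions: 35% H2O2, H2SO4 (cat.), MeOH, 23 °C; then TsOH (cat.), PhMe, 80 °C (−MeOH)
Reagents that add atoms: hydrogen peroxide, OO
Why: Baeyer–Villiger/Dakin-type oxidation, in which the o-alkoxyaryl group shifts 1,2 from the formyl carbon to oxygen in the Criegee adduct, the formate is methanolysed and the new phenol lactonises onto the neighbouring ester, which fixes O1 next to the future C2 without touching C3 or the allyl group.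

Step 9
Reactants: 18 (3R)-5-(4-allylphenoxy)-3-(chloromethyl)-7-iodo-1,4-benzodioxin-2(3H)-one; 10 1-(4-allylphenoxy)-5-iodo-2,3-bis(methoxymethoxy)benzene
Product: 21 (2R)-1-[3-(4-allylphenoxy)-4,5-bis(methoxymethoxy)phenyl]-2-[2-(4-allylphenoxy)-6-hydroxy-4-iodophenoxy]-3-chloropropan-1-ol (C1 epimers), via lactol 19 (not isolated), via arylmagnesium chloride 20 (not isolated)
Conditions: DIBAL-H (1.05 equiv), CH2Cl2, −78 °C; then 20 [from 10 (1.5 equiv), iPrMgCl·LiCl (0.95 equiv per 10), THF, −15 °C], −78 → 0 °C; Rochelle salt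
Reagents that add atoms: none
Why: Half-reduction of the aryl lactone gives the aluminium lactolate, whose open α-aryloxy aldehyde is trapped by the aryl Grignard made by I/Mg exchange (no free iPrMgCl is left to touch the ring-A iodide); the new carbinol centre is a mixture that step 10 re-sets, and C2 is retained.

Step 10
Reactants: 21 (2R)-1-[3-(4-allylphenoxy)-4,5-bis(methoxymethoxy)phenyl]-2-[2-(4-allylphenoxy)-6-hydroxy-4-iodophenoxy]-3-chloropropan-1-ol
Product: 22 (2S,3R)-5-(4-allylphenoxy)-2-[3-(4-allylphenoxy)-4,5-bis(methoxymethoxy)phenyl]-3-(chloromethyl)-7-iodo-2,3-dihydro-1,4-benzodioxine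
Conditions: CSA (0.3 equiv), 4 Å MS, CH2Cl2, 23 °C
Reagents that add atoms: none
Why: Acid-mediated SN1 cyclodehydration through the p-alkoxybenzyl cation closes the 1,4-dioxane ring, and reversible ionisation gives the thermodynamically preferred trans (diequatorial) isomer, so C2 becomes S under control of C3.

Step 11
Reactants: 22 (2S,3R)-5-(4-allylphenoxy)-2-[3-(4-allylphenoxy)-4,5-bis(methoxymethoxy)phenyl]-3-(chloromethyl)-7-iodo-2,3-dihydro-1,4-benzodioxine; 4 potassium allyltrifluoroborate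
Product: 23 (2S,3R)-7-allyl-5-(4-allylphenoxy)-2-[3-(4-allylphenoxy)-4,5-bis(methoxymethoxy)phenyl]-3-(chloromethyl)-2,3-dihydro-1,4-benzodioxine
Conditions: 4 (1.3 equiv), PdCl2(dppf) (3 mol %), K2CO3, THF/H2O, 60 °C
Reagents that add atoms: none
Why: Suzuki–Miyaura sp2–sp3 coupling at the only aryl halide left (C7–I) installs the third allyl group, while the primary alkyl chloride, the MOM ethers and both stereocentres are inert to Pd(dppf) and carbonate.

Step 12
Reactants: 24 2-bromophenol
Product: 25 2-bromo-4-iodophenol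
Conditions: NIS, TsOH (cat.), MeCN, 0 → 23 °C
Reagents that add atoms: N-iodosuccinimide, O=C1CCC(=O)N1I
Why: Electrophilic aromatic iodination goes para to the OH and gives a C–I bond that couples before the C–Br bond.

Step 13
Reactants: 25 2-bromo-4-iodophenol; 4 potassium allyltrifluoroborate
Product: 26 4-allyl-2-bromophenol
Conditions: 4 (1.05 equiv), PdCl2(dppf) (3 mol %), K2CO3, THF/H2O, 55 °C
Reagents that add atoms: none
Why: Suzuki–Miyaura allylation is chemoselective for C–I over C–Br with a non-bulky bisphosphine and one equivalent of the borate, so the ortho bromide is kept for the biaryl bond.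

Step 14
Reactants: 26 4-allyl-2-bromophenol
Product: 27 4-allyl-2-(4,4,5,5-tetramethyl-1,3,2-dioxaborolan-2-yl)phenol
Conditions: B2pin2, PdCl2(dppf) (3 mol %), KOAc, dioxane, 80 °C
Reagents that add atoms: bis(pinacolato)diboron, CC1(C)OB(OC1(C)C)B1OC(C)(C)C(C)(C)O1
Why: Miyaura borylation with the weak base KOAc converts the aryl bromide to the pinacol boronate without homocoupling and tolerates the free phenol and the allyl group.

Step 15
Reactants: 26 4-allyl-2-bromophenol; 27 4-allyl-2-(4,4,5,5-tetramethyl-1,3,2-dioxaborolan-2-yl)phenol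
Product: 28 magnolol (5,5'-diallylbiphenyl-2,2'-diol)
Conditions: SPhos Pd G2 (2 mol %), K3PO4, dioxane/H2O, 60 °C
Reagents that add atoms: none
Why: Suzuki–Miyaura cross-coupling of the two ortho-hydroxyaryl halves forms the biaryl bond, and the biarylphosphine catalyst handles the ortho-substituted, unprotected partners at a temperature that spares the allyl groups.

Step 16
Reactants: 23 (2S,3R)-7-allyl-5-(4-allylphenoxy)-2-[3-(4-allylphenoxy)-4,5-bis(methoxymethoxy)phenyl]-3-(chloromethyl)-2,3-dihydro-1,4-benzodioxine; 28 magnolol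
Product: 29 5,5'-diallyl-2'-({(2S,3S)-7-allyl-5-(4-allylphenoxy)-2-[3-(4-allylphenoxy)-4,5-bis(methoxymethoxy)phenyl]-2,3-dihydro-1,4-benzodioxin-3-yl}methoxy)biphenyl-2-ol (magnolianin bis-MOM ether)
Conditions: 28 (3 equiv), K2CO3, KI (cat.), DMF, 70 °C
Reagents that add atoms: none
Why: Williamson ether synthesis (SN2, iodide-assisted) at the primary chloride with excess biphenol gives the mono-ether; both stereocentres are untouched, and C3 is now called S only because CH2OAr ranks below C2.

Step 17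
Reactants: 29 magnolianin bis-MOM ether
Product: 30 magnolianin
Conditions: NaHSO4·SiO2, CH2Cl2, 23 °C
Reagents that add atoms: none
Why: Mild heterogeneous acid hydrolysis of the phenolic MOM acetals in a non-nucleophilic medium leaves the allyl groups intact, and any reversible opening at C2 returns to the trans ring.

## Compound list

1 | catechol | Oc1ccccc1O | starting material
2 | 1-bromo-4-iodobenzene | Brc1ccc(I)cc1 | starting material
3 | 2-(4-bromophenoxy)phenol | Oc1ccccc1Oc1ccc(Br)cc1 | intermediate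
4 | potassium allyltrifluoroborate | [K+].C=CC[B-](F)(F)F | starting material
5 | 2-(4-allylphenoxy)phenol | Oc1ccccc1Oc1ccc(CC=C)cc1 | intermediate
6 | 2-(4-allylphenoxy)-4-iodophenol | Oc1ccc(I)cc1Oc1ccc(CC=C)cc1 | intermediate
7 | 3-(4-allylphenoxy)-2-hydroxy-5-iodobenzaldehyde | O=Cc1cc(I)cc(Oc2ccc(CC=C)cc2)c1O | intermediate
8 | 3-(4-allylphenoxy)-2-hydroxy-5-iodophenyl formate | O=COc1cc(I)cc(Oc2ccc(CC=C)cc2)c1O | intermediate
9 | 3-(4-allylphenoxy)-5-iodobenzene-1,2-diol | Oc1cc(I)cc(Oc2ccc(CC=C)cc2)c1O | intermediate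
10 | 1-(4-allylphenoxy)-5-iodo-2,3-bis(methoxymethoxy)benzene | COCOc1cc(I)cc(Oc2ccc(CC=C)cc2)c1OCOC | intermediate
11 | methyl (2R)-oxirane-2-carboxylate | COC(=O)[C@H]1CO1 | starting material
12 | sodium 2-(4-allylphenoxy)-6-formyl-4-iodophenoxide | [Na+].[O-]c1c(C=O)cc(I)cc1Oc1ccc(CC=C)cc1 | intermediate
13 | [2-(4-allylphenoxy)-6-formyl-4-iodophenoxy]triphenylphosphonium chloride | [Cl-].O=Cc1cc(I)cc(Oc2ccc(CC=C)cc2)c1O[P+](c1ccccc1)(c1ccccc1)c1ccccc1 | intermediate
14 | {[(2S)-3-chloro-1-methoxy-1-oxopropan-2-yl]oxy}triphenylphosphonium 2-(4-allylphenoxy)-6-formyl-4-iodophenoxide | COC(=O)[C@H](O[P+](c1ccccc1)(c1ccccc1)c1ccccc1)CCl.[O-]c1c(C=O)cc(I)cc1Oc1ccc(CC=C)cc1 | intermediate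
15 | methyl (2R)-2-[2-(4-allylphenoxy)-6-formyl-4-iodophenoxy]-3-chloropropanoate | COC(=O)[C@@H](Oc1c(C=O)cc(I)cc1Oc1ccc(CC=C)cc1)CCl | intermediate
16 | methyl (2R)-2-[2-(4-allylphenoxy)-6-(formyloxy)-4-iodophenoxy]-3-chloropropanoate | COC(=O)[C@@H](Oc1c(OC=O)cc(I)cc1Oc1ccc(CC=C)cc1)CCl | intermediate
17 | methyl (2R)-2-[2-(4-allylphenoxy)-6-hydroxy-4-iodophenoxy]-3-chloropropanoate | COC(=O)[C@@H](Oc1c(O)cc(I)cc1Oc1ccc(CC=C)cc1)CCl | intermediate
18 | (3R)-5-(4-allylphenoxy)-3-(chloromethyl)-7-iodo-1,4-benzodioxin-2(3H)-one | O=C1Oc2cc(I)cc(Oc3ccc(CC=C)cc3)c2O[C@H]1CCl | intermediate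
19 | (3R)-5-(4-allylphenoxy)-3-(chloromethyl)-7-iodo-2,3-dihydro-1,4-benzodioxin-2-ol (formed as its aluminium lactolate) | OC1Oc2cc(I)cc(Oc3ccc(CC=C)cc3)c2O[C@H]1CCl | intermediate
20 | [3-(4-allylphenoxy)-4,5-bis(methoxymethoxy)phenyl]magnesium chloride | COCOc1cc([Mg]Cl)cc(Oc2ccc(CC=C)cc2)c1OCOC | intermediate
21 | (2R)-1-[3-(4-allylphenoxy)-4,5-bis(methoxymethoxy)phenyl]-2-[2-(4-allylphenoxy)-6-hydroxy-4-iodophenoxy]-3-chloropropan-1-ol (C1 epimers) | OC(c1cc(OCOC)c(OCOC)c(Oc2ccc(CC=C)cc2)c1)[C@H](CCl)Oc1c(O)cc(I)cc1Oc1ccc(CC=C)cc1 | intermediate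
22 | (2S,3R)-5-(4-allylphenoxy)-2-[3-(4-allylphenoxy)-4,5-bis(methoxymethoxy)phenyl]-3-(chloromethyl)-7-iodo-2,3-dihydro-1,4-benzodioxine (trans) | C=CCc1ccc(Oc2cc([C@@H]3Oc4cc(I)cc(Oc5ccc(CC=C)cc5)c4O[C@H]3CCl)cc(OCOC)c2OCOC)cc1 | intermediate
23 | (2S,3R)-7-allyl-5-(4-allylphenoxy)-2-[3-(4-allylphenoxy)-4,5-bis(methoxymethoxy)phenyl]-3-(chloromethyl)-2,3-dihydro-1,4-benzodioxine (trans) | C=CCc1ccc(Oc2cc([C@@H]3Oc4cc(CC=C)cc(Oc5ccc(CC=C)cc5)c4O[C@H]3CCl)cc(OCOC)c2OCOC)cc1 | intermediate
24 | 2-bromophenol | Oc1ccccc1Br | starting material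
25 | 2-bromo-4-iodophenol | Oc1ccc(I)cc1Br | intermediate
26 | 4-allyl-2-bromophenol | Oc1ccc(CC=C)cc1Br | intermediate
27 | 4-allyl-2-(4,4,5,5-tetramethyl-1,3,2-dioxaborolan-2-yl)phenol | Oc1ccc(CC=C)cc1B1OC(C)(C)C(C)(C)O1 | intermediate
28 | magnolol (5,5'-diallylbiphenyl-2,2'-diol) | C=CCc1ccc(O)c(-c2cc(CC=C)ccc2O)c1 | intermediate
29 | magnolianin bis-MOM ether: 5,5'-diallyl-2'-({(2S,3S)-7-allyl-5-(4-allylphenoxy)-2-[3-(4-allylphenoxy)-4,5-bis(methoxymethoxy)phenyl]-2,3-dihydro-1,4-benzodioxin-3-yl}methoxy)biphenyl-2-ol | C=CCc1ccc(Oc2cc([C@@H]3Oc4cc(CC=C)cc(Oc5ccc(CC=C)cc5)c4O[C@H]3COc3ccc(CC=C)cc3-c3cc(CC=C)ccc3O)cc(OCOC)c2OCOC)cc1 | intermediate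
30 | magnolianin: 5-{(2S,3S)-7-allyl-5-(4-allylphenoxy)-3-[(5,5'-diallyl-2'-hydroxybiphenyl-2-yloxy)methyl]-2,3-dihydro-1,4-benzodioxin-2-yl}-3-(4-allylphenoxy)benzene-1,2-diol | C=CCc1ccc(Oc2cc([C@@H]3Oc4cc(CC=C)cc(Oc5ccc(CC=C)cc5)c4O[C@H]3COc3ccc(CC=C)cc3-c3cc(CC=C)ccc3O)cc(O)c2O)cc1 | target

## Totals and risks

Total step count: 17. Longest linear sequence: 11 steps (1–2–3–4–5–6–9–10–11–16–17, or equally 1–2–3–4–7–8–9–10–11–16–17).

The three steps most likely to fail:

**Step 7 (proposed new chloro-aryloxylation).** It may give the vicinal dichloride or the 3-aryloxy regioisomer instead of 15. The fallback uses known chemistry, sets out from 11 and 7 and comes back at 15. Compound 11 is opened with HCl in dioxane at 0 °C (chloride at C3, C2 untouched) to methyl (2S)-3-chloro-2-hydroxypropanoate F1. F1 is then coupled with 7 under Mitsunobu conditions (PPh3, DIAD, toluene, 0 → 23 °C), which inverts C2 and gives 15. This costs one extra step.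

**Step 9 (DIBAL-H, then aryl Grignard).** The basic reagent may eliminate the β-chloride or epimerise C2 of the transient α-aryloxy aldehyde. The fallback sets out from 18 and 10 and comes back at 22, so 21 and step 10 are bypassed. Reductive acetylation of 18 (DIBAL-H, −78 °C; then Ac2O, pyridine, DMAP) gives the lactol acetate F2. Compound 10 is converted by iPrMgCl·LiCl, B(OMe)3 and aqueous KHF2 into the potassium aryltrifluoroborate F3. BF3·OEt2-promoted oxocarbenium arylation of F2 with F3 (CH2Cl2/MeCN, −20 °C) then forms the C2–aryl bond under non-basic conditions and gives trans-22 directly.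

**Step 16 (mono-etherification of magnolol).** The hydrogen-bonded, hindered biphenolate may react sluggishly at the β-oxygenated primary chloride or alkylate twice. The fallback sets out from 23 and 26 and comes back at 29, forming the ether before the biaryl bond. The unhindered monophenol 26 is used in large excess (K2CO3, KI, DMF, 70 °C) to give the 4-allyl-2-bromophenyl ether F4. Suzuki–Miyaura coupling of F4 with boronate 27 (SPhos Pd G2, K3PO4, dioxane/H2O, 60 °C) then closes the biaryl and gives 29.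

Further compounds
F1 | step 7 | methyl (2S)-3-chloro-2-hydroxypropanoate | COC(=O)[C@H](O)CCl
F2 | step 9 | (3R)-5-(4-allylphenoxy)-3-(chloromethyl)-7-iodo-2,3-dihydro-1,4-benzodioxin-2-yl acetate | CC(=O)OC1Oc2cc(I)cc(Oc3ccc(CC=C)cc3)c2O[C@H]1CCl
F3 | step 9 | potassium [3-(4-allylphenoxy)-4,5-bis(methoxymethoxy)phenyl]trifluoroborate | [K+].COCOc1cc([B-](F)(F)F)cc(Oc2ccc(CC=C)cc2)c1OCOC
F4 | step 16 | (2S,3S)-7-allyl-3-[(4-allyl-2-bromophenoxy)methyl]-5-(4-allylphenoxy)-2-[3-(4-allylphenoxy)-4,5-bis(methoxymethoxy)phenyl]-2,3-dihydro-1,4-benzodioxine | C=CCc1ccc(Oc2cc([C@@H]3Oc4cc(CC=C)cc(Oc5ccc(CC=C)cc5)c4O[C@H]3COc3ccc(CC=C)cc3Br)cc(OCOC)c2OCOC)cc1
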